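A direct plan would close ring C last: the diprenylated salicylaldehyde A1 (from 2,4,6-trihydroxybenzaldehyde A4) would be ionised by a chiral acid to an oxocarbenium ion and would add the ring B styrene A2 in a hetero-[4+2] to give the 4-methoxyflavan A3; C4 would then be oxidised to the ketone.
Its weakest steps would be: (1) the enantioselective intermolecular cycloaddition, without precedent for a simple styrene and run in acid beside three prenyl alkenes and three MOM ethers; (2) the hydrolysis of the C4 methyl ether and the oxidation of the alcohol, two steps that would only correct the oxidation level; (3) the twofold C-prenylation of A4 in aqueous alkali, which would give statistical mixtures with mono-, gem-di- and O-alkylated products.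

The route rests on the C2–C1' bond. C2 is the β-carbon of the vinylogous ester O1–C2=C3–C4=O in ring C and the only stereocentre, and C1' of ring B has two free ortho positions. Rings A and C are therefore completed first as an achiral 6,8-diprenylchromone, and ring B is attached last as an arylboronic acid by a rhodium-catalysed enantioselective 1,4-addition. This single operation joins the two halves, gives the flavanone at the right oxidation level and sets C2 in an irreversible C–C bond formation. No cycloaddition and no C4 redox correction remain, and all three prenyl groups are placed regiospecifically: by twofold Claisen rearrangement and cross-metathesis on ring A, by ortho-directed bromine–lithium exchange on ring B.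

Key step: step 9

Assumption: the sense of induction of the (S)-configured biaryl bisphosphine on the chromone is taken to follow the quadrant model established for 2-cyclohexenone (aryl to the Re face of C2, giving 2S); should it be opposite, the (R)-ligand would be used.

**Chromone fragment (rings A and C)**

Step 1
Reactants: 1 2,4,6-trihydroxyacetophenone; 2 allyl bromide (3-bromoprop-1-ene)
Product: 3 1-[2-hydroxy-4,6-bis(prop-2-en-1-yloxy)phenyl]ethan-1-one
Conditions: 2 (2.1 equiv), K2CO3 (2.2 equiv), acetone, reflux
Reagents that add atoms: none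
Why: Williamson etherification with a weak base alkylates the 4-OH and one of the two equivalent ortho-OH groups, while the remaining ortho-OH is held in a hydrogen bond to the acetyl group and stays free, as is usual for 2,4,6-trihydroxyaryl ketones.

Step 2
Reactants: 3 1-[2-hydroxy-4,6-bis(prop-2-en-1-yloxy)phenyl]ethan-1-one
Product: 4 1-[2,4,6-trihydroxy-3,5-di(prop-2-en-1-yl)phenyl]ethan-1-one
Conditions: PhNEt2, 200 °C, sealed tube, N2
Reagents that add atoms: none
Why: The twofold aromatic Claisen rearrangement ([3,3]-sigmatropic) is regioconvergent here, because the carbon that bears the acetyl group is blocked, so each allyl group ends at C3 or C5, either directly or through an ortho-dienone followed by a Cope shift, and enolisation gives the single 3,5-diallyl product.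

Step 3
Reactants: 4 1-[2,4,6-trihydroxy-3,5-di(prop-2-en-1-yl)phenyl]ethan-1-one
Product: 5 1-[2-hydroxy-4,6-bis(methoxymethoxy)-3,5-di(prop-2-en-1-yl)phenyl]ethan-1-one
Conditions: MOMCl (2.3 equiv), iPr2NEt (3 equiv), CH2Cl2, 0 °C → rt
Reagents that add atoms: chloromethyl methyl ether, COCCl
Why: Williamson-type MOM ether formation protects the 4-OH and one ortho-OH, while the other ortho-OH is hydrogen bonded to the ketone, reacts far more slowly and is kept for the later closure of ring C.

Step 4
Reactants: 5 1-[2-hydroxy-4,6-bis(methoxymethoxy)-3,5-di(prop-2-en-1-yl)phenyl]ethan-1-one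
Product: 6 1-[2-hydroxy-4,6-bis(methoxymethoxy)-3,5-bis(3-methylbut-2-en-1-yl)phenyl]ethan-1-one
Conditions: second-generation Grubbs catalyst RuCl2(=CHPh)(H2IMes)(PCy3) (5 mol%), 2-methylbut-2-ene (excess), CH2Cl2, 40 °C, sealed tube
Reagents that add atoms: 2-methylbut-2-ene, CC=C(C)C
Why: Olefin cross-metathesis of the two terminal allyl groups with an excess of the trisubstituted alkene exchanges =CH2 for =CMe2 and releases propene, a standard way of turning allyl arenes into prenyl arenes that tolerates MOM ethers and the chelated phenol.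

Step 5
Reactants: 6 1-[2-hydroxy-4,6-bis(methoxymethoxy)-3,5-bis(3-methylbut-2-en-1-yl)phenyl]ethan-1-one
Product: 8 5,7-bis(methoxymethoxy)-6,8-bis(3-methylbut-2-en-1-yl)-4H-chromen-4-one, via enaminone 7 (not isolated)
Conditions: Me2NCH(OMe)2 (3 equiv), toluene, 100 °C; evaporation; AcOH, toluene, 60 °C
Reagents that add atoms: N,N-dimethylformamide dimethyl acetal, COC(OC)N(C)C
Why: Condensation of the methyl ketone with the amide acetal gives the enaminone, and mild acid then triggers 6-endo addition of the free phenol and loss of dimethylamine (enaminone route to chromones), which closes ring C through the O1–C2 bond under conditions too weak to cleave the MOM ethers or to cyclise the prenyl groups.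

**Ring B fragment**

Step 6
Reactants: 9 2,4,6-tribromoanisole (1,3,5-tribromo-2-methoxybenzene); 10 prenyl bromide (1-bromo-3-methylbut-2-ene)
Product: 13 1,5-dibromo-2-methoxy-3-(3-methylbut-2-en-1-yl)benzene, via aryllithium 11 (not isolated), via arylcopper 12 (not isolated)
Conditions: n-BuLi (1.05 equiv), Et2O, −78 °C; CuBr·SMe2 (1.1 equiv), −78 → −40 °C; 10 (1.3 equiv), −40 → 0 °C
Reagents that add atoms: none
Why: Bromine–lithium exchange takes place at one of the two equivalent bromines next to the methoxy group, which coordinates lithium and stabilises the ortho anion, in preference to the para bromine, and the arylcopper formed by transmetalation is alkylated by prenyl bromide at its CH2 terminus (SN2) to give the linear prenyl arene.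

Step 7
Reactants: 13 1,5-dibromo-2-methoxy-3-(3-methylbut-2-en-1-yl)benzene
Product: 16 5-bromo-2-methoxy-3-(3-methylbut-2-en-1-yl)phenol, via aryllithium 14 (not isolated), via lithium aryltrimethoxyborate 15 (not isolated)
Conditions: n-BuLi (1.05 equiv), Et2O, −78 °C; B(OMe)3 (2 equiv), −78 °C → rt; 30% H2O2, 2 M NaOH, 0 °C → rt; HCl to pH 5
Reagents that add atoms: hydrogen peroxide, OO
Why: A second ortho-directed bromine–lithium exchange removes the remaining bromine next to the methoxy group, and boration followed by alkaline hydrogen peroxide turns the aryl–lithium bond into a phenol by a 1,2-aryl shift from boron to oxygen (borate oxidation), conditions under which the electron-rich prenyl alkene is not epoxidised.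

Step 8
Reactants: 16 5-bromo-2-methoxy-3-(3-methylbut-2-en-1-yl)phenol
Product: 20 [3-hydroxy-4-methoxy-5-(3-methylbut-2-en-1-yl)phenyl]boronic acid, via trimethylsilyl ether 17 (not isolated), via aryllithium 18 (not isolated), via lithium aryltriisopropoxyborate 19 (not isolated)
Conditions: (Me3Si)2NH (0.6 equiv), THF, 60 °C, evaporation; B(OiPr)3 (1.3 equiv), THF/toluene, −78 °C, then n-BuLi (1.15 equiv) added slowly; 1 M HCl, 0 °C
Reagents that add atoms: triisopropyl borate, CC(C)OB(OC(C)C)OC(C)C; water, O
Why: Transient O-silylation masks the phenol, bromine–lithium exchange at the last bromine with the borate already present (in situ quench) traps the aryllithium as the borate before it can attack the silyl ether, and dilute acid sets free both the boronic acid and the phenol, which is not ortho to the prenyl group and so cannot cyclise onto it.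

**Key step and endgame**

Step 9
Reactants: 8 5,7-bis(methoxymethoxy)-6,8-bis(3-methylbut-2-en-1-yl)-4H-chromen-4-one; 20 [3-hydroxy-4-methoxy-5-(3-methylbut-2-en-1-yl)phenyl]boronic acid
Product: 21 (2S)-2-[3-hydroxy-4-methoxy-5-(3-methylbut-2-en-1-yl)phenyl]-5,7-bis(methoxymethoxy)-6,8-bis(3-methylbut-2-en-1-yl)-2,3-dihydro-4H-chromen-4-one
Conditions: [RhCl(C2H4)2]2 (2.5 mol%), (S)-MeO-F12-BIPHEP = (S)-6,6'-dimethoxy-2,2'-bis[bis(3,4,5-trifluorophenyl)phosphino]-1,1'-biphenyl (5.5 mol%), KOH (10 mol%), 20 (2.0 equiv), 1,4-dioxane/H2O (10:1), 40 °C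
Reagents that add atoms: none
Why: Rhodium-catalysed asymmetric 1,4-addition of an arylboronic acid to an enone (Hayashi–Miyaura reaction), a reaction type that is known to turn chromones into flavanones: the hydroxo complex of monovalent rhodium with the bisphosphine takes the aryl group from boron by transmetalation, the C2=C3 bond of 8 coordinates and inserts into the Rh–aryl bond so that the aryl group is bound to C2 and an oxa-π-allyl rhodium enolate spans C3–C4–O, and water protonates C3 and returns the hydroxo complex. No ring is closed, since ring C is already present in 8; the step forms only the C2–C1' bond, which joins the two fragments and completes the flavanone skeleton at the ketone oxidation level. C2 is the only new stereocentre and is controlled by the catalyst: the C2-symmetric (S)-bisphosphine leaves one open quadrant for the flat chromone, so that the aryl group is delivered to the Re face of C2 (O1 > C3 > H), which corresponds to 2S. The step needs 1,4- over 1,2-selectivity, which the soft aryl–rhodium species and the 5-OMOM group beside the C4 carbonyl secure, and it needs protonation of the rhodium enolate to outrun β-elimination of the O1 phenoxide (opening of ring C to a 2'-hydroxychalcone), which the aqueous and almost base-free medium secures. The three prenyl alkenes are trisubstituted and unactivated and should not insert into the Rh–aryl bond, the ring B phenol is no stronger an acid than the boronic acid and should be tolerated, and both positions ortho to boron (C2' and C6') are unsubstituted, so that transmetalation is not hindered. Because the C–C bond formation is irreversible, the configuration at C2 cannot be lost through a chalcone, as it can in a reversible oxa-Michael ring closure.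

Step 10
Reactants: 21 (2S)-2-[3-hydroxy-4-methoxy-5-(3-methylbut-2-en-1-yl)phenyl]-5,7-bis(methoxymethoxy)-6,8-bis(3-methylbut-2-en-1-yl)-2,3-dihydro-4H-chromen-4-one
Product: 22 isoamoritin, (2S)-5,7-dihydroxy-2-[3-hydroxy-4-methoxy-5-(3-methylbut-2-en-1-yl)phenyl]-6,8-bis(3-methylbut-2-en-1-yl)-2,3-dihydro-4H-chromen-4-one
Conditions: HCl (1.25 M in MeOH), 0 °C → rt
Reagents that add atoms: none
Why: Acid-catalysed acetal exchange with methanol removes both MOM ethers as dimethoxymethane under the standard conditions for prenylated flavanones, and the low temperature and an early stop should keep the freed phenols from adding to the neighbouring prenyl alkenes and leave C2, which mild acid does not epimerise, as S.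

**Compound list**

1 | 2,4,6-trihydroxyacetophenone | CC(=O)c1c(O)cc(O)cc1O | starting material
2 | allyl bromide (3-bromoprop-1-ene) | C=CCBr | starting material
3 | 1-[2-hydroxy-4,6-bis(prop-2-en-1-yloxy)phenyl]ethan-1-one | CC(=O)c1c(O)cc(OCC=C)cc1OCC=C | intermediate
4 | 1-[2,4,6-trihydroxy-3,5-di(prop-2-en-1-yl)phenyl]ethan-1-one | CC(=O)c1c(O)c(CC=C)c(O)c(CC=C)c1O | intermediate
5 | 1-[2-hydroxy-4,6-bis(methoxymethoxy)-3,5-di(prop-2-en-1-yl)phenyl]ethan-1-one | CC(=O)c1c(O)c(CC=C)c(OCOC)c(CC=C)c1OCOC | intermediate
6 | 1-[2-hydroxy-4,6-bis(methoxymethoxy)-3,5-bis(3-methylbut-2-en-1-yl)phenyl]ethan-1-one | CC(=O)c1c(O)c(CC=C(C)C)c(OCOC)c(CC=C(C)C)c1OCOC | intermediate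
7 | (E)-3-(dimethylamino)-1-[2-hydroxy-4,6-bis(methoxymethoxy)-3,5-bis(3-methylbut-2-en-1-yl)phenyl]prop-2-en-1-one (enaminone) | CN(C)/C=C/C(=O)c1c(O)c(CC=C(C)C)c(OCOC)c(CC=C(C)C)c1OCOC | intermediate
8 | 5,7-bis(methoxymethoxy)-6,8-bis(3-methylbut-2-en-1-yl)-4H-chromen-4-one | O=c1ccoc2c(CC=C(C)C)c(OCOC)c(CC=C(C)C)c(OCOC)c12 | intermediate
9 | 2,4,6-tribromoanisole (1,3,5-tribromo-2-methoxybenzene) | COc1c(Br)cc(Br)cc1Br | starting material
10 | prenyl bromide (1-bromo-3-methylbut-2-ene) | CC(C)=CCBr | starting material
11 | (3,5-dibromo-2-methoxyphenyl)lithium | COc1c(Br)cc(Br)cc1[Li] | intermediate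
12 | (3,5-dibromo-2-methoxyphenyl)copper | COc1c(Br)cc(Br)cc1[Cu] | intermediate
13 | 1,5-dibromo-2-methoxy-3-(3-methylbut-2-en-1-yl)benzene | COc1c(Br)cc(Br)cc1CC=C(C)C | intermediate
14 | [5-bromo-2-methoxy-3-(3-methylbut-2-en-1-yl)phenyl]lithium | COc1c([Li])cc(Br)cc1CC=C(C)C | intermediate
15 | lithium [5-bromo-2-methoxy-3-(3-methylbut-2-en-1-yl)phenyl]trimethoxyborate | [Li+].COc1c([B-](OC)(OC)OC)cc(Br)cc1CC=C(C)C | intermediate
16 | 5-bromo-2-methoxy-3-(3-methylbut-2-en-1-yl)phenol | COc1c(O)cc(Br)cc1CC=C(C)C | intermediate
17 | [5-bromo-2-methoxy-3-(3-methylbut-2-en-1-yl)phenoxy]trimethylsilane | COc1c(O[Si](C)(C)C)cc(Br)cc1CC=C(C)C | intermediate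
18 | [4-methoxy-3-(3-methylbut-2-en-1-yl)-5-(trimethylsilyloxy)phenyl]lithium | COc1c(O[Si](C)(C)C)cc([Li])cc1CC=C(C)C | intermediate
19 | lithium triisopropoxy[4-methoxy-3-(3-methylbut-2-en-1-yl)-5-(trimethylsilyloxy)phenyl]borate | [Li+].COc1c(O[Si](C)(C)C)cc([B-](OC(C)C)(OC(C)C)OC(C)C)cc1CC=C(C)C | intermediate
20 | [3-hydroxy-4-methoxy-5-(3-methylbut-2-en-1-yl)phenyl]boronic acid | COc1c(O)cc(B(O)O)cc1CC=C(C)C | intermediate
21 | (2S)-2-[3-hydroxy-4-methoxy-5-(3-methylbut-2-en-1-yl)phenyl]-5,7-bis(methoxymethoxy)-6,8-bis(3-methylbut-2-en-1-yl)-2,3-dihydro-4H-chromen-4-one | COc1c(O)cc([C@@H]2CC(=O)c3c(OCOC)c(CC=C(C)C)c(OCOC)c(CC=C(C)C)c3O2)cc1CC=C(C)C | intermediate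
22 | isoamoritin | COc1c(O)cc([C@@H]2CC(=O)c3c(O)c(CC=C(C)C)c(O)c(CC=C(C)C)c3O2)cc1CC=C(C)C | target

**Totals and risks**

Total step count: 10. Longest linear sequence: 7 steps (steps 1 to 5, 9 and 10).

Steps most likely to fail:

Step 9. The carborhodation of the electron-rich, fully substituted chromone may be slow, so that protodeboronation of the boronic acid and opening of ring C by β-elimination of the phenoxide take over, or the facial selectivity may be poor. The fallback would set C2 in a ring closure instead; it sets out from 6 and 16 and comes back at 21. Compound 16 would be silylated and lithiated as in step 8 (through 17 and 18) and the aryllithium quenched with DMF to give 3-hydroxy-4-methoxy-5-(3-methylbut-2-en-1-yl)benzaldehyde F1. Claisen–Schmidt condensation of 6 with F1 (KOH, EtOH, rt) would give the 2'-hydroxychalcone (E)-1-[2-hydroxy-4,6-bis(methoxymethoxy)-3,5-bis(3-methylbut-2-en-1-yl)phenyl]-3-[3-hydroxy-4-methoxy-5-(3-methylbut-2-en-1-yl)phenyl]prop-2-en-1-one F2. An intramolecular oxa-Michael addition under a quinidine- or quinine-derived bifunctional thiourea (pseudoenantiomer chosen to give the 2S configuration) would then close ring C to 21, whose enantiomeric purity would be raised by crystallisation or by chromatography on a chiral phase if needed.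

Step 2. One allyl group may stay on oxygen, the ortho-allylphenols may cyclise to dihydrobenzofurans, or the electron-rich triol may decompose at 200 °C. The fallback would place the two carbon substituents by halogenation and cross-coupling instead of rearrangement; it sets out from 1 and comes back at 6, so that steps 1 to 4 are not needed. Twofold iodination of 1 (N-iodosuccinimide, MeCN, 0 °C; only C3 and C5 are free) would give 1-(2,4,6-trihydroxy-3,5-diiodophenyl)ethan-1-one F3. Protection as in step 3 would give 1-[2-hydroxy-3,5-diiodo-4,6-bis(methoxymethoxy)phenyl]ethan-1-one F4. A twofold Stille coupling with tributyl(3-methylbut-2-en-1-yl)stannane (Pd(PPh3)4, a complex of zerovalent palladium, DMF, 90 °C) would give 6.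

Step 8. n-BuLi or the aryllithium may attack the silyl ether, the exchange may be incomplete, or the electron-rich boronic acid may be protodeboronated on acidic work-up. The fallback would introduce boron by catalysis instead of by an organolithium; it sets out from 16 and comes back at 20. Miyaura borylation of 16 (bis(pinacolato)diboron, PdCl2(dppf), KOAc, 1,4-dioxane, 85 °C), which tolerates the free phenol, would give 2-methoxy-3-(3-methylbut-2-en-1-yl)-5-(4,4,5,5-tetramethyl-1,3,2-dioxaborolan-2-yl)phenol F5. Transesterification with diethanolamine would give the crystalline 5-(1,3,6,2-dioxazaborocan-2-yl)-2-methoxy-3-(3-methylbut-2-en-1-yl)phenol F6, and brief hydrolysis with dilute HCl would give 20.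

**Further compounds**

F1 | step 9 | 3-hydroxy-4-methoxy-5-(3-methylbut-2-en-1-yl)benzaldehyde | COc1c(O)cc(C=O)cc1CC=C(C)C
F2 | step 9 | (E)-1-[2-hydroxy-4,6-bis(methoxymethoxy)-3,5-bis(3-methylbut-2-en-1-yl)phenyl]-3-[3-hydroxy-4-methoxy-5-(3-methylbut-2-en-1-yl)phenyl]prop-2-en-1-one | COCOc1c(CC=C(C)C)c(OCOC)c(CC=C(C)C)c(O)c1C(=O)/C=C/c1cc(O)c(OC)c(CC=C(C)C)c1
F3 | step 2 | 1-(2,4,6-trihydroxy-3,5-diiodophenyl)ethan-1-one | CC(=O)c1c(O)c(I)c(O)c(I)c1O
F4 | step 2 | 1-[2-hydroxy-3,5-diiodo-4,6-bis(methoxymethoxy)phenyl]ethan-1-one | CC(=O)c1c(O)c(I)c(OCOC)c(I)c1OCOC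
F5 | step 8 | 2-methoxy-3-(3-methylbut-2-en-1-yl)-5-(4,4,5,5-tetramethyl-1,3,2-dioxaborolan-2-yl)phenol | COc1c(O)cc(B2OC(C)(C)C(C)(C)O2)cc1CC=C(C)C
F6 | step 8 | 5-(1,3,6,2-dioxazaborocan-2-yl)-2-methoxy-3-(3-methylbut-2-en-1-yl)phenol | COc1c(O)cc(B2OCCNCCO2)cc1CC=C(C)C
A1 | direct plan | 2-hydroxy-4,6-bis(methoxymethoxy)-3,5-bis(3-methylbut-2-en-1-yl)benzaldehyde | O=Cc1c(O)c(CC=C(C)C)c(OCOC)c(CC=C(C)C)c1OCOC
A2 | direct plan | 5-ethenyl-2-methoxy-1-(methoxymethoxy)-3-(3-methylbut-2-en-1-yl)benzene | C=Cc1cc(CC=C(C)C)c(OC)c(OCOC)c1
A3 | direct plan | (2S,4S)-4-methoxy-2-[4-methoxy-3-(methoxymethoxy)-5-(3-methylbut-2-en-1-yl)phenyl]-5,7-bis(methoxymethoxy)-6,8-bis(3-methylbut-2-en-1-yl)chromane | CO[C@H]1C[C@@H](c2cc(CC=C(C)C)c(OC)c(OCOC)c2)Oc2c(CC=C(C)C)c(OCOC)c(CC=C(C)C)c(OCOC)c12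
A4 | direct plan | 2,4,6-trihydroxybenzaldehyde | O=Cc1c(O)cc(O)cc1O
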